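**The bench rule.** If every reagent charged did one turnover, the amber flask, with 1.2 equiv of reagent on 0.050 M of substrate at 25 °C, should have cleared its substrate. That is the rule of thumb for an excess, and the amber readings break it.

| setting | amber | teal | flask |
|---|---|---|---|
| substrate | 0.050 M | 0.050 M | 0.050 M |
| reagent | 1.2 equiv | 1.8 equiv | 1.20 equiv |
| temperature | 25 °C | 10 °C | 25 °C |
| remark | the very flask that is asked about, followed so far | run made earlier |  |
| time |  |  | 5.0 d |

- amber (time / h: target / %, substrate / %): 10.0: 23, 78; 15.0: 25, 80; 20.0: 20, 76; 30.0: 23, 78; 48.0: 20, 79; 72.0: 18, 77; 120: 14, 82
- teal (time / h: target / %, substrate / %): 3.00: 8, 94; 6.00: 11, 89; 10.0: 18, 83; 12.0: 20, 80; 15.0: 24, 78; 20.0: 27, 75; 25.0: 31, 71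

(scatter of a reading: 2 percentage points)

- Wednesday's: at 5.0 d take out 90 % of the by-product then present, then wait 40 h
- Friday's: change nothing and wait 40 h more
- Thursday's: at 5.0 d raise the temperature by 20 K, then wait 40 h
- Monday's: at 5.0 d add reagent, 50.0 % of the amount charged, then wait 40 h

- target, in percent of the substrate first charged, at 5.0 d
- the option that brings most further target ("none" if no option brings more than 2 percentage points) (Wednesday's / Friday's / Thursday's / Monday's / none)
- target present, in percent of the substrate first charged, after Wednesday's
- target present, in percent of the substrate first charged, after Monday's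

- the volume of additions can be left aside
- the numbers in the tables scatter with a standard deviation of 2 percentage points
- what may be going on: substrate + reagent -> target + by-product; substrate + reagent + by-product -> target + 2 by-product; target -> over-reaction product; 2 reagent -> homo dimer

**The border.** From 10.0 h on, the amber substrate merely scatters, and the mean of its readings puts the substrate gone at 21.4 %. Dividing this by the charge gives the turnover share s, the part of the reagent charged that ended in a turnover: 17.9 %. So reagent, though in excess on paper, behaved as the limiting reagent. I supposed the rest went to homo dimer. The teal run, with more reagent and colder, read 29.0 % of its substrate gone by 25.0 h, more than the amber figure, and it was still moving, so I did not put the amber stop down to the substrate.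

**My count.** The target reading at 120 h is the asked moment: 14 %, give or take 2 percentage points. Reading the substrate gone as target made, I took target to have fallen that far from 21.4 %, and pro rata that is a drain worth 2.5 points over 40 h. Wednesday's, Friday's and Thursday's add no reagent, so I counted no new turnovers for them, and for Wednesday's I reckoned about 11.5 %. Monday's adds reagent, and s on it promises 11 points, so I reckoned about 22.2 % and chose Monday's.

**The forecast.** It gave 15 % at 5.0 d, 15 % after Wednesday's and 20 % after Monday's, and chose Monday's, saying “Fresh reagent helps under either explanation”; my Monday figure stood above its figure and my Wednesday figure below.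

**The result.** The amber flask gave 16.5 % at 5.0 d, 14.8 % after Wednesday's and 41.7 % after Monday's; the best option was Monday's.

    substrate + reagent → target + by-product (k = 2.70 × 10⁻⁴ M⁻¹ s⁻¹, Ea = 70.0 kJ mol⁻¹)
    substrate + reagent + by-product → target + 2 by-product (k = 0.180 M⁻² s⁻¹, Ea = 41.0 kJ mol⁻¹)
    target → over-reaction product (k = 7.50 × 10⁻⁷ s⁻¹, Ea = 116 kJ mol⁻¹)
    2 reagent → homo dimer (k = 0.00450 M⁻¹ s⁻¹, Ea = 52.0 kJ mol⁻¹)
    (constants at 25 °C)

**Counting again.** Monday's net gain in the amber flask was 25 points, more than the 8.2 points I had counted after the drain, so the net target gained per reagent added came to 42.0 % against s of 17.9 %. The neighbour flask, the same charge read at 12 d, got no new reagent, so s on its charge still promised 21.4 % of substrate gone. In that neighbour flask reagent stood at 0 % of its own charge and substrate at 77.4 %, and target of 10.5 % and over-reaction product of 12.1 % added up to 22.6 %.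

(The earlier runs and the new flask stem from a simulated flask with made-up constants, and the scatter is random.)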